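Which of the four flasks, differing in temperature, would hold the most target after 30 d?

| setting | grey | blue | ochre | Thursday's | Tuesday's | Sunday's | Wednesday's |
|---|---|---|---|---|---|---|---|
| substrate | 10 mM | 10 mM | 10 mM | 10 mM | 10 mM | 10 mM | 10 mM |
| partner | 11 mM | 11 mM | 16 mM | 11.0 mM | 11.0 mM | 11.0 mM | 11.0 mM |
| capture agent | 1.5 mM | 6 mM | 3 mM | 3.00 mM | 3.00 mM | 3.00 mM | 3.00 mM |
| temperature | 62 °C | 112 °C | 62 °C | 100 °C | 70 °C | 40 °C | 130 °C |
| remark | run made earlier | run made earlier | run made earlier |  |  |  |  |
| time |  |  |  | 30 d | 30 d | 30 d | 30 d |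

| run | time / d | target / % |
|---|---|---|
| grey | 30.0 | 64 |
| grey | 60.0 | 63 |
| grey | 100 | 63 |
| grey | 120 | 65 |
| grey | 150 | 68 |
| grey | 200 | 62 |
| grey | 250 | 65 |
| blue | 1.25 | 48 |
| blue | 3.00 | 48 |
| blue | 6.00 | 48 |
| blue | 8.00 | 50 |
| blue | 12.0 | 47 |
| blue | 15.0 | 45 |
| blue | 20.0 | 46 |
| ochre | 20.0 | 71 |
| ochre | 60.0 | 70 |
| ochre | 100 | 71 |
| ochre | 150 | 73 |
| ochre | 250 | 73 |

(standard deviation of a reading: 1.5 percentage points)

1. the flask that comes out highest in amount of target, in percent of the substrate charged, or "all alike" when all lie within 1.5 percentage points (Thursday's / Tuesday's / Sunday's / Wednesday's / all alike)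
2. target at the end, in percent of the substrate charged, Thursday's
3. target at the end, in percent of the substrate charged, Tuesday's
4. target at the end, in percent of the substrate charged, Sunday's
5. target at the end, in percent of the substrate charged, Wednesday's

- the earlier runs were read with a standard deviation of 1.5 percentage points

I took the settings in turn. More partner should raise the plateau, and ochre at [partner] = 16 mM first read 71% against grey's 64% at [partner] = 11 mM. But ochre also held more capture agent, so the two settings could not be separated, and the four flasks share [partner] = 11.0 mM and [capture agent] = 3.00 mM. Blue at 112 °C first read 48%, lower than grey at 62 °C; blue also held more capture agent, so I took a lower plateau with heat as a working guess. By that reading Sunday's should win, but a plateau counts for a flask that reaches it within 30 d. From the first flat readings, ochre's at 20.0 d and blue's at 1.25 d, I reckoned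

halving step = 12.5 K

This is the temperature rise that, as read from these two runs, halves the time to the plateau. It is rough, because both times are ceilings and the runs differ in charge. Counting down from ochre's time, I got

Sunday's: 67.7 d

Tuesday's: 12.8 d

My estimate for Sunday's was longer than 30 d, so I expected it below its plateau. My estimate for Tuesday's was shorter and that flask was cooler than Thursday's and Wednesday's, so I put Tuesday's highest.

The forecast differed and named Sunday's, with 51% for Thursday's, 60.5% for Tuesday's, 66% for Sunday's and 44% for Wednesday's. Its caveat ran: “Equilibrium took under 20 d at 62 °C, so at 40 °C, 30 d may fall short.”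

The flasks gave 55.5% for Thursday's, 63.2% for Tuesday's, 27.4% for Sunday's and 37.0% for Wednesday's, so Tuesday's came out highest.

    substrate ⇌ open intermediate (K = 0.570, k = 0.0190 h⁻¹, Ea = 104 kJ mol⁻¹, ΔH = −45.0 kJ mol⁻¹)
    partner → second intermediate (k = 0.500 h⁻¹, Ea = 102 kJ mol⁻¹)
    open intermediate + second intermediate → target (k = 19.0 M⁻¹ h⁻¹, Ea = 78.0 kJ mol⁻¹)
    2 second intermediate → homo product (k = 1.20 M⁻¹ h⁻¹, Ea = 86.0 kJ mol⁻¹)
    open intermediate → decomposed reagent (k = 0.00170 h⁻¹, Ea = 120 kJ mol⁻¹)
    second intermediate + capture agent → trapped intermediate (k = 0.220 M⁻¹ h⁻¹, Ea = 66.0 kJ mol⁻¹)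
    (constants at 70 °C)

In Sunday's, second intermediate was made 15.2 times faster than it was used up at 1.78 d, and at 12 d it stood at 7.51 mM with 0.92% of the partner charge left. The opening of substrate then ran on, with a forward half-life of 50 d at 30.0 d, when Sunday's held 66.5% substrate and 27.4% target. With the 12.5 K halving step I had estimated 67.7 d to the plateau for Sunday's; that flask's substrate reached half conversion at 51.6 d, and at 300 d it held 58.2% target.

For a flask like Sunday's kept at 65 °C, the halving step gives 16.9 d, shorter than 30 d, so it should stand near its plateau. It gave 63.1% target, with 17.1% substrate remaining.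

All runs are simulated from invented constants, and the scatter is random.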